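The constants are made up; the result is computed.

In 20 s, with this little catalyst, the flask stops short of rest, so you have to reckon what stands at the stop.

    starting material + coupling partner + catalyst ⇌ catalyst + target (K1 = 760 M⁻¹, k1 = 4.0 × 10⁶ M⁻² s⁻¹)
    second substrate + coupling partner + catalyst → catalyst + second product (k2 = 4.0 × 10⁶ M⁻² s⁻¹)
    coupling partner + protic impurity → quenched reagent (k3 = 760 M⁻¹ s⁻¹)
    starting material ⇌ dormant form (K4 = 2.1, k4 = 0.0097 s⁻¹)

the same everywhere: starting material 1.0 mM; second substrate 1.00 mM; protic impurity 0.0500 mM; catalyst 10 µM; time 20 s

| charge | coupling partner |
|---|---|
| oak | 1.00 mM |
| maple | 1.50 mM |

1. which of these there is most of at the end, counted by the starting material in it, oak (target / starting material)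
2. which of these there is most of at the end, counted by the starting material in it, maple (target / starting material)
3. how much there is at the end of the one of these that leads, in percent of the starting material charged: oak
4. how much there is at the end of the one of these that leads, in percent of the starting material charged: maple

Carry one quantity: the balance share, the part of the starting-material-and-target pair that is starting material once step 1 has balanced, which is one over one plus 760 M⁻¹ times the free coupling partner. In oak, with the partner at the mean used below, step 1 relaxes with a half-life near 9.68 s, shorter than the time, so the balance is a fair guide. With the partner held at its oak charge, the impurity goes with a half-life of 0.912 s, also shorter, which leaves oak about 0.950 mM of partner.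

Start with the loose bracket. The ceiling is the charge, 100 %. Step 4, run forward with nothing returning, keeps 82.4 % out of the dormant form. With the partner held at 0.950 mM, that gives oak a floor of 47.9 %.

Now replace oak's partner curve by a rough mean, midway between 0.950 mM and nothing: 0.475 mM. At that mean the second substrate, now pseudo-first-order, gives 0.316 mM of second product, and balance gives 0.265 mM of target. So my estimate leaves oak with 0.369 mM of partner and a balance share of 78.1 %. The same steps for maple give 0.655 mM and 66.8 %.

Multiplying each share by 82.4 % sets the lower edge, so my bracket for starting material is 64.4 % to 78.1 % in oak and 55.0 % to 66.8 % in maple. My reckoning puts starting material ahead in both, since 760 M⁻¹ times either estimated end partner stays below one.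

The forecast gives starting material at 66 % for oak and starting material at 59 % for maple, inside both brackets: “unreacted starting material still leads in both flasks”.

The flask gives starting material at 65.8 % in oak and starting material at 58.0 % in maple, so the forecast stands. Oak's free partner reads 0.382 mM against my 0.369 mM, and its pair reads 76.7 % starting material against 78.1 %. Neither flask is at rest at 20.0 s. At 200 s, oak's starting material is down to 36.8 % and maple's to 34.4 %, and oak's target has fallen to 3.11 % with 60.1 % dormant. Oak's dormant form per starting material, 1.63, is still below 2.1.

In a flask like maple but with 6.0 mM of partner, the same steps leave an estimated 4.35 mM and a share of 23.2 %, so my bracket for starting material runs from 19.1 % to 23.2 %, and target should lead. That flask gives 21.8 % starting material and 71.7 % target.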